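Any E left over when a flask is stopped may still turn into X, so for beta and gamma the question is how long each clock runs against the flask's own pace. E turns into X under held L, with D formed on the way.

| setting | noon | dusk | beta | gamma |
|---|---|---|---|---|
| E | 0.27 M | 0.49 M | 0.20 M | 0.44 M |
| L | 35 mM (held) | 35 mM (held) | 35 mM (held) | 35 mM (held) |
| temperature | −20 °C | 5 °C | −15 °C | 25 °C |
| remark | run made earlier | run made earlier |  |  |
| time |  |  | 15 min | 8.0 min |

- noon (time / min: X / %): 10.0: 3.2; 30.0: 10.4; 50.0: 16.0; 80.0: 22.3
- dusk (time / min: X / %): 2.50: 6.4; 8.00: 16.4; 15.0: 21.9; 20.0: 24.5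

(scatter of a reading: 0.3 percentage points)

- the flask that ends with the higher amount of X, in percent of the E charged, or "neither" when 2 percentage points or less lies between them (beta / gamma / neither)
- final X, as a percentage of the E charged, in beta
- final X, as a percentage of the E charged, in gamma

- at the start none of L is in solution
- in a conversion D counts as not yet reacted

Both runs flatten, and with L held each curve can be read as pseudo-first-order. The logarithm of the first slope over the last slope, divided by the time between their midpoints, gives a relaxation constant, read as 0.0120 min⁻¹ in noon and 0.102 min⁻¹ in dusk. Taking its logarithm as straight in temperature, with the different charges carried along and gamma an extrapolation, gives the turnover count, the time allowed multiplied by the constant at that temperature: 0.276 for beta and 4.54 for gamma.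

Beta's count equals noon's at 23.0 min, so interpolating noon's readings puts beta near 7.89 %. Gamma's count is higher than the 2.04 of dusk's last reading, so gamma should stand on the flat part, well above beta.

The forecast, reading “relaxation towards a plateau”, gives 8 % for beta and 21.5 % for gamma, so gamma.

The flasks give 8.66 % in beta and 18.1 % in gamma, so gamma ends higher.

    E ⇌ D (K = 1.20, k = 0.00556 s⁻¹, Ea = 93.0 kJ mol⁻¹, ΔH = −33.0 kJ mol⁻¹)
    E + J → X (k = 0.0985 M⁻¹ s⁻¹, Ea = 55.0 kJ mol⁻¹)
    J + D → Q (k = 0.216 M⁻¹ s⁻¹, Ea = 47.0 kJ mol⁻¹)
    E + X → Z (k = 0.0136 M⁻¹ s⁻¹, Ea = 53.0 kJ mol⁻¹)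
    L ⇌ J, rate k5*(csat - [J]) (kL = 0.0387 s⁻¹)
    (constants at 25 °C)

At 0.276 turnovers, beta stops at 15 min with E at 89 %; left to 150 min it reaches X 43.3 %, more than gamma's 21.9 % at 80.0 min, so the order of the two turns round. A flask like beta kept at −30 °C, reckoned from beta's count along the same straight line, counts 0.0762 turnovers, noon's count at 6.35 min, earlier than its first reading of 3.2 % at 10.0 min, and it ends with X at 1.95 %.

The data are calculated with made-up constants; scatter was added.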